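## Structural features

The target is the 4-methoxybenzoate of a daucane diol: a trans-fused bicyclo[5.3.0]decene in which cyclopentane ring A (C1–C5) and cycloheptene ring B (C1, C5–C10) share the C1–C5 bond (daucane atom labels are used in the text; in the systematic azulene names C1, C2, C3, C4, C5, C6, C7, C8, C9, C10 appear as 8a, 1, 2, 3, 3a, 4, 5, 6, 7, 8). It has four stereocentres, (1S,4R,5S,6S): quaternary C1 (methyl C15), the ring-fusion methine C5 with H5 trans to C15, the tertiary carbinol C4 (OH cis to C15, isopropyl on the other face) and the secondary allylic carbinol C6 that carries the ester, its oxygen cis to H5 and 1,3-anti to the C4 hydroxyl. C1, C5 and C4 are contiguous and C6 adjoins C5, so every stereocentre sits on or next to the ring fusion. Fragile groups are the secondary allylic ester at C6 (ionisation and allylic transposition under acid), the tertiary C4 hydroxyl, which is β to C6 (dehydration, and retro-aldol cleavage whenever C6 is a ketone), and the trisubstituted C7=C8 alkene. The real difficulty is the C1–C5–C4 triad, two fully substituted carbons flanking the ring-fusion methine of a trans-fused five-membered ring: a closure of ring A at C5 from a chain on C1 is expected to be cis on geometric grounds. Two features decide the plan. Ring B hides a mirror plane: C6 is flanked by C5–C1(CH3) and C7=C8(CH3), so at the dienone level (C6=O, C1=C5, C7=C8) ring B is an achiral 3,6-dimethylcyclohepta-2,6-dienone with homotopic β-carbons, and the key step exploits exactly this by making C1 quaternary through desymmetrising addition of the C2–C3–C4(isopropyl) chain while the untouched arm survives as C7=C8–C14. Second, H5 and O4 stand trans across C4–C5 and H5 is cis to O6, the pattern left when an epoxide at C4–C5 is opened at C5 by a hydrogen that migrates from C6.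

## Logic of the disconnections

24 ⇒ 22 + 23. Cut: the acyl C–O bond at O6. The ionisable allylic ester is introduced last so that it never meets a Lewis acid. Gain: the aromatic fragment is removed. Demand: acylation must take the secondary allylic hydroxyl and leave the tertiary one.

22 ⇒ 21. Cut: the C6–H bond (carbinol back to enone carbonyl). The 1,3-anti relation of O6 to O4 is the signature of a hydride delivered internally from O4. Gain: one stereocentre less. Demand: the tertiary hydroxyl must direct, and reduction must be 1,2.

21 ⇒ 20. Cut: the C5–H bond, exchanged for a C5–O bond, the hydrogen being returned to C6 (reverse of a 1,2-hydride shift). The trans ring fusion and the C4 carbinol become one epoxide, so the ring-fusion problem turns into a question of epoxide face. Demand: ionisation at C5 and not at C4, with H6 anti-periplanar to the C5–O bond.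

20 ⇒ 19. Cut: both C–O bonds of the epoxide. Gain: C4 and C5 become sp2 and only C1 and C6 remain stereogenic. Demand: oxygen must go to the tetrasubstituted C4=C5 alkene and not to C7=C8, on the face of the C6 hydroxyl.

19 ⇒ 18. Cut: the C6–H bond. C6 is used as a relay stereocentre that carries the information of C1 to C4 and C5 and is then consumed. Demand: hydride to the carbonyl face anti to C15.

18 ⇒ 15. Cut: the C4=C5 bond (aldol condensation, closure of ring A). Closing ring A at the alkene level avoids creating the ring-fusion stereocentre in a closure that would be cis. Gain: bicycle to monocycle with no stereochemical demand. Demand: enolisation on the ring side (C5) and dehydration into conjugation.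

15 ⇒ 8 + 12 (used as 13). Cut: the C1–C2 bond at the quaternary carbon, the key disconnection. Gain: a C9 achiral, mirror-symmetric ring and a C6 chain; the only stereocentre that needs an external chiral influence is set here. Demand: a catalyst that distinguishes the enantiotopic faces of a β-methyl enone, 1,4-selectivity and a single addition.

8 ⇒ 6 ⇒ 5 ⇒ 3 ⇒ 1. Cut: one ring carbon (the CH between the carbonyl and a methyl-bearing carbon) is taken out of 8 by reversing a one-carbon ring enlargement (6), then the cyclopropane C–C bonds (5), the O–Si bond (3) and the C–CH3 bond (1). Gain: a commercial six-membered enone. Demand: two kinetic α′-deprotonations and carbenoid attack on the silyl enol ether double bond only.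

12 ⇒ 11 ⇒ 9 + 10. Cut: the two ketal C–O bonds, then the acyl C–C bond. Gain: two commercial reagents. Demand: the acylation must outrun loss of HBr.

## Other disconnections considered

Alternative 1: Cut C7=C8 of ring B by ring-closing metathesis. The diene A1 (ring A complete, vinyl group on the C6 carbinol, 3-methylbut-3-enyl chain on C1) would close with the second-generation Grubbs catalyst to 22. This is the plan that comes to mind first. It is not preferred because A1 already contains all four stereocentres: the hard triad C1/C5/C4 is only moved into a long linear preparation of a fully substituted cyclopentane, and the closure must form a trisubstituted alkene in a seven-membered ring next to a crowded carbinol. The hidden symmetry of ring B is not used and the step count is higher.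

Alternative 2: Cut the same two bonds as the chosen plan (C1–C2 and C4–C5) but form C4–C5 as an aldol addition in the flask of the conjugate addition. The nucleophile added to 8 would carry the free isopropyl ketone and the metal dienolate would close ring A directly, which would save three to four steps. It is not preferred because the tether on C1 can reach the planar enolate carbon C5 only on the face it already occupies, so the torsion about C1–C5 fits the cis mode and the expected product is the cis-fused isomer A2. The trans isomer 21 could then arise only by retro-aldol equilibration, whose position cannot be predicted with confidence. The chosen plan passes through 18, where no ring-fusion stereocentre exists, and sets H5 by a stereospecific shift.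

Alternative 3: Cut C1–C5 and reconnect C1–C6, a pinacol-type ring contraction and expansion of a decalin. In the cis-decalin A3 (angular carbinol at C6, equatorial mesylate at C5 anti-periplanar to the C6–C1 bond, tertiary carbinol at C4) base would induce migration of C1 from C6 to C5, contracting one six-membered ring to ring A and expanding the other to ring B, to give 21 stereospecifically. The idea is sound mechanistically, but A3 needs three contiguous cis oxygenated stereocentres, and its dienol precursor has two nearly identical trisubstituted alkenes flanking the carbinol, so a selective dihydroxylation is doubtful. Migration of C3 from C4 would also compete, and the sequence is clearly longer.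

Key step: step 7

Assumption: the sense of induction of the chiral ligand in step 7 and of the oxazaborolidine in step 9 (C4=C5 alkenyl arm as the large group) is taken from the usual models for these catalysts; the mirror-image catalyst would be used if the opposite sense were found.

## Steps

Step 1
Reactants: 1 3-methylcyclohex-2-en-1-one
Product: 3 rac-3,6-dimethylcyclohex-2-en-1-one, via lithium dienolate 2 (not isolated)
Conditions: LiN(i-Pr)2 (1.05 equiv), THF, −78 °C; MeI, −78 → 0 °C
Reagents that add atoms: iodomethane, CI
Why: Kinetic deprotonation of a cyclohexenone by the amide base takes the α′ proton (ring position 6) and gives the cross-conjugated dienolate 2, which is C-methylated (enolate alkylation); the new stereocentre is of no consequence because it becomes sp2 again in step 2.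

Step 2
Reactants: 3 rac-3,6-dimethylcyclohex-2-en-1-one
Product: 5 [(2,5-dimethylcyclohexa-1,5-dien-1-yl)oxy]trimethylsilane, via lithium dienolate 4 (not isolated)
Conditions: LiN(i-Pr)2 (1.1 equiv), THF, −78 °C; Me3SiCl, −78 → 0 °C; non-aqueous work-up
Reagents that add atoms: chlorotrimethylsilane, C[Si](C)(C)Cl
Why: A second kinetic α′-deprotonation (now of the methine) and O-silylation of dienolate 4 give the 2-silyloxy-1,3-diene (silyl enol ether formation); amide base at −78 °C avoids the thermodynamic linear dienolate.

Step 3
Reactants: 5 [(2,5-dimethylcyclohexa-1,5-dien-1-yl)oxy]trimethylsilane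
Product: 6 rac-trimethyl[(3,6-dimethylbicyclo[4.1.0]hept-2-en-1-yl)oxy]silane
Conditions: Et2Zn (1.5 equiv), CH2I2 (3.0 equiv), CH2Cl2, 0 °C → rt
Reagents that add atoms: diiodomethane, ICI
Why: Simmons–Smith cyclopropanation in its Et2Zn/CH2I2 form: the electrophilic zinc carbenoid selects the electron-rich silyl enol ether double bond of the diene and leaves the methyl-substituted alkene; the cyclopropane is cis-fused by necessity and racemic, which is irrelevant because both stereocentres disappear in step 4.

Step 4
Reactants: 6 rac-trimethyl[(3,6-dimethylbicyclo[4.1.0]hept-2-en-1-yl)oxy]silane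
Product: 8 3,6-dimethylcyclohepta-2,6-dien-1-one, via chloro ketone 7 (not isolated)
Conditions: FeCl3 (2.2 equiv), DMF, 0 °C → rt; then NaOAc, MeOH, 65 °C
Reagents that add atoms: none
Why: FeCl3 oxidises the siloxycyclopropane to a cyclopropyloxy radical whose β-scission of the internal bond enlarges the ring by one carbon to a tertiary radical that takes chlorine from a second FeCl3 (oxidative ring expansion of a siloxycyclopropane); acetate then removes HCl from β-chloro ketone 7 by E1cB elimination to the conjugated, achiral dienone 8.

Step 5
Reactants: 9 3-bromopropanoyl chloride; 10 isopropylmagnesium chloride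
Product: 11 1-bromo-4-methylpentan-3-one
Conditions: Fe(acac)3 (3 mol %), THF, −78 °C, 15 min; aq NH4Cl
Reagents that add atoms: none
Why: Iron-catalysed acylation of a Grignard reagent by an acid chloride is complete within minutes at −78 °C, faster than addition to the ketone formed or loss of HBr, and tolerates the primary alkyl bromide.

Step 6
Reactants: 11 1-bromo-4-methylpentan-3-one
Product: 12 2-(2-bromoethyl)-5,5-dimethyl-2-(propan-2-yl)-1,3-dioxane
Conditions: 2,2-dimethylpropane-1,3-diol (1.5 equiv), HC(OEt)3 (1.2 equiv), TsOH·H2O (2 mol %), CH2Cl2, rt
Reagents that add atoms: 2,2-dimethylpropane-1,3-diol, OCC(C)(C)CO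
Why: Acid-catalysed ketalisation driven by the orthoformate as water scavenger; the six-membered dioxane ketal is chosen because the derived β-metallated ketal resists intramolecular attack on the ketal carbon during formation and use of the Grignard reagent.

Step 7
Reactants: 8 3,6-dimethylcyclohepta-2,6-dien-1-one; 12 2-(2-bromoethyl)-5,5-dimethyl-2-(propan-2-yl)-1,3-dioxane
Product: 15 (S)-6-{2-[5,5-dimethyl-2-(propan-2-yl)-1,3-dioxan-2-yl]ethyl}-3,6-dimethylcyclohept-2-en-1-one, via Grignard reagent 13 (not isolated), via magnesium dienolate 14 (not isolated)
Conditions: 12, Mg turnings, Et2O, 25–35 °C; then 8, Cu(OTf)2 (3 mol %), (S)-1-(1-hydroxy-4-methylpentan-2-yl)-3-mesityl-4,5-dihydroimidazol-3-ium hexafluorophosphate (4 mol %), Et2O, −30 → 0 °C, slow addition of 13 (1.3 equiv); aq NH4Cl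
Reagents that add atoms: none
Why: The step is a copper-catalysed enantioselective conjugate addition of a Grignard reagent to a β-methyl cyclic enone, the established entry to quaternary β-carbons, run here on a dienone whose two enone arms are mirror images. Mechanism: 13 deprotonates the imidazolinium salt to an alkoxide-tethered carbene on monovalent copper, transmetalation gives a chiral alkylcopper–magnesium species that forms a π-complex with one C=C of 8 (magnesium on the carbonyl oxygen), oxidative addition at the β-carbon gives a σ-alkyl trivalent copper enolate, and reductive elimination forms the C1–C2 bond and releases dienolate 14, which is protonated on work-up. No ring is closed; the step joins the C9 ring fragment and the C6 chain fragment at the carbon that becomes quaternary, so all fifteen skeletal carbons are in place. The single new stereocentre (C1, S) is controlled by the chiral ligand alone: 8 has a mirror plane through C6=O and the midpoint of C9–C10, the top face of one arm and the bottom face of the other are homotopic, and a catalyst that prefers one local enone face therefore gives the same enantiomer from either arm. The selectivities needed are 1,4 over 1,2 (copper catalysis, slow addition, low temperature), mono- over bis-addition (after the first addition the second enone is locked in the unreactive cross-conjugated dienolate 14) and face selectivity (ligand). The ketal is inert to the organometallic, and the arm left untouched is exactly the C7=C8–C14 unit of the target, so ring B needs no later adjustment.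

Step 8
Reactants: 15 (S)-6-{2-[5,5-dimethyl-2-(propan-2-yl)-1,3-dioxan-2-yl]ethyl}-3,6-dimethylcyclohept-2-en-1-one
Product: 18 (8aS)-6,8a-dimethyl-3-(propan-2-yl)-2,7,8,8a-tetrahydroazulen-4(1H)-one, via diketone 16 (not isolated), via aldol adduct 17 (not isolated)
Conditions: 2 M aq HCl, THF, 50 °C; then solvent exchange, TsOH·H2O (0.2 equiv), toluene, 110 °C, Dean–Stark
Reagents that add atoms: none
Why: Aqueous acid frees the isopropyl ketone (16); the enol of the ring ketone at C5 then adds to it in a 5-(enolexo)-exo-trig aldol closure of ring A (17), and loss of water gives the conjugated tetrasubstituted C4=C5 alkene (aldol condensation, cyclopentene annulation). The competing enol of the side-chain ketone could only close a strained bridged ketol that cannot dehydrate to a stable enone and therefore reverts; no stereocentre is formed and C1 is untouched.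

Step 9
Reactants: 18 (8aS)-6,8a-dimethyl-3-(propan-2-yl)-2,7,8,8a-tetrahydroazulen-4(1H)-one
Product: 19 (4R,8aS)-6,8a-dimethyl-3-(propan-2-yl)-1,2,4,7,8,8a-hexahydroazulen-4-ol
Conditions: (S)-1-methyl-3,3-diphenyltetrahydro-1H,3H-pyrrolo[1,2-c][1,3,2]oxazaborole (0.2 equiv), catecholborane (1.5 equiv), toluene, −78 °C; aq NaOH
Reagents that add atoms: none
Why: Corey–Bakshi–Shibata reduction: the ketone binds the oxazaborolidine–borane complex with the fully substituted C4=C5 alkenyl arm as the large group and hydride is delivered 1,2 to one carbonyl face, giving the carbinol whose hydroxyl lies on the face of C15 (6R in daucane labels); reagent control is used because this relay stereocentre decides the face of the next two steps.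

Step 10
Reactants: 19 (4R,8aS)-6,8a-dimethyl-3-(propan-2-yl)-1,2,4,7,8,8a-hexahydroazulen-4-ol
Product: 20 (3R,3aS,4R,8aS)-3,3a-epoxy-6,8a-dimethyl-3-(propan-2-yl)-1,2,3,3a,4,7,8,8a-octahydroazulen-4-ol
Conditions: VO(acac)2 (5 mol %), t-BuOOH (1.3 equiv), CH2Cl2, 0 °C; aq Na2S2O3
Reagents that add atoms: tert-butyl hydroperoxide, CC(C)(C)OO
Why: Hydroxyl-directed epoxidation: the allylic alkoxide binds the pentavalent vanadium tert-butylperoxo complex, which delivers oxygen to the alkene on the face of the hydroxyl; of the two allylic alkenes the tetrasubstituted C4=C5 bond is the more nucleophilic and should react first.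

Step 11
Reactants: 20 (3R,3aS,4R,8aS)-3,3a-epoxy-6,8a-dimethyl-3-(propan-2-yl)-1,2,3,3a,4,7,8,8a-octahydroazulen-4-ol
Product: 21 (3R,3aR,8aS)-3-hydroxy-6,8a-dimethyl-3-(propan-2-yl)-2,3,3a,7,8,8a-hexahydroazulen-4(1H)-one
Conditions: BF3·OEt2 (0.2 equiv), CH2Cl2, −78 → −40 °C; aq NaHCO3
Reagents that add atoms: none
Why: Semipinacol rearrangement of a 2,3-epoxy alcohol: the Lewis acid opens the C5–O bond while the carbinol hydrogen on C6, anti-periplanar to that bond because hydroxyl and epoxide are syn, shifts to C5 with inversion there. The hydrogen therefore arrives on the face opposite the epoxide oxygen, that is trans to C15, the C4–O bond is kept with retention as the tertiary hydroxyl, and C6 becomes the enone carbonyl. Ionisation at C5 is favoured over C4 because only it is assisted by the migrating hydride and ends in a conjugated oxocarbenium ion.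

Step 12
Reactants: 21 (3R,3aR,8aS)-3-hydroxy-6,8a-dimethyl-3-(propan-2-yl)-2,3,3a,7,8,8a-hexahydroazulen-4(1H)-one
Product: 22 (3R,3aS,4S,8aS)-6,8a-dimethyl-3-(propan-2-yl)-1,2,3,3a,4,7,8,8a-octahydroazulene-3,4-diol
Conditions: Me4NBH(OAc)3 (5 equiv), MeCN/AcOH 1:1, −30 °C; aq NaHCO3
Reagents that add atoms: none
Why: Evans–Saksena reduction: exchange of an acetate of the triacetoxyborohydride for the tertiary C4 alkoxide is followed by intramolecular hydride delivery to the C6 carbonyl from the face of that oxygen through a six-membered transition state, giving the 1,3-anti diol (new centre 6S in daucane labels); internal delivery also secures 1,2- over 1,4-reduction of the enone.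

Step 13
Reactants: 22 (3R,3aS,4S,8aS)-6,8a-dimethyl-3-(propan-2-yl)-1,2,3,3a,4,7,8,8a-octahydroazulene-3,4-diol; 23 4-methoxybenzoyl chloride
Product: 24 (3R,3aS,4S,8aS)-3-hydroxy-6,8a-dimethyl-3-(propan-2-yl)-1,2,3,3a,4,7,8,8a-octahydroazulen-4-yl 4-methoxybenzoate
Conditions: 23 (1.3 equiv), pyridine (3 equiv), DMAP (0.1 equiv), CH2Cl2, 0 °C → rt
Reagents that add atoms: none
Why: DMAP-catalysed acylation by the acid chloride (nucleophilic catalysis); the secondary allylic hydroxyl reacts while the hindered tertiary hydroxyl does not, and no stereocentre is touched.

## Compound list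

1 | 3-methylcyclohex-2-en-1-one | CC1=CC(=O)CCC1 | starting material
2 | lithium 5-methylcyclohexa-1,5-dien-1-olate | [Li]OC1=CCCC(C)=C1 | intermediate
3 | rac-3,6-dimethylcyclohex-2-en-1-one | CC1=CC(=O)C(C)CC1 | intermediate
4 | lithium 2,5-dimethylcyclohexa-1,5-dien-1-olate | [Li]OC1=C(C)CCC(C)=C1 | intermediate
5 | [(2,5-dimethylcyclohexa-1,5-dien-1-yl)oxy]trimethylsilane | C[Si](C)(C)OC1=C(C)CCC(C)=C1 | intermediate
6 | rac-trimethyl[(3,6-dimethylbicyclo[4.1.0]hept-2-en-1-yl)oxy]silane (cis-fused cyclopropane, racemic) | CC1=CC2(O[Si](C)(C)C)CC2(C)CC1 | intermediate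
7 | rac-6-chloro-3,6-dimethylcyclohept-2-en-1-one | CC1=CC(=O)CC(C)(Cl)CC1 | intermediate
8 | 3,6-dimethylcyclohepta-2,6-dien-1-one (achiral) | CC1=CC(=O)C=C(C)CC1 | intermediate
9 | 3-bromopropanoyl chloride | O=C(Cl)CCBr | starting material
10 | isopropylmagnesium chloride, (CH3)2CHMgCl | CC(C)[Mg]Cl | starting material
11 | 1-bromo-4-methylpentan-3-one | CC(C)C(=O)CCBr | intermediate
12 | 2-(2-bromoethyl)-5,5-dimethyl-2-(propan-2-yl)-1,3-dioxane | CC(C)C1(CCBr)OCC(C)(C)CO1 | intermediate
13 | {2-[5,5-dimethyl-2-(propan-2-yl)-1,3-dioxan-2-yl]ethyl}magnesium bromide | CC(C)C1(CC[Mg]Br)OCC(C)(C)CO1 | intermediate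
14 | bromomagnesium (S)-3-{2-[5,5-dimethyl-2-(propan-2-yl)-1,3-dioxan-2-yl]ethyl}-3,6-dimethylcyclohepta-1,6-dien-1-olate | Br[Mg]OC1=C[C@](C)(CCC2(C(C)C)OCC(C)(C)CO2)CCC(C)=C1 | intermediate
15 | (S)-6-{2-[5,5-dimethyl-2-(propan-2-yl)-1,3-dioxan-2-yl]ethyl}-3,6-dimethylcyclohept-2-en-1-one | O=C1C=C(C)CC[C@@](C)(CCC2(C(C)C)OCC(C)(C)CO2)C1 | intermediate
16 | (S)-3,6-dimethyl-6-(4-methyl-3-oxopentyl)cyclohept-2-en-1-one | O=C1C=C(C)CC[C@@](C)(CCC(=O)C(C)C)C1 | intermediate
17 | (8aS)-3-hydroxy-6,8a-dimethyl-3-(propan-2-yl)-2,3,3a,7,8,8a-hexahydroazulen-4(1H)-one, mixture of isomers at C3 and C3a | O=C1C=C(C)CC[C@@]2(C)CCC(O)(C(C)C)C12 | intermediate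
18 | (8aS)-6,8a-dimethyl-3-(propan-2-yl)-2,7,8,8a-tetrahydroazulen-4(1H)-one | O=C1C=C(C)CC[C@@]2(C)CCC(C(C)C)=C12 | intermediate
19 | (4R,8aS)-6,8a-dimethyl-3-(propan-2-yl)-1,2,4,7,8,8a-hexahydroazulen-4-ol | O[C@@H]1C=C(C)CC[C@@]2(C)CCC(C(C)C)=C12 | intermediate
20 | (3R,3aS,4R,8aS)-3,3a-epoxy-6,8a-dimethyl-3-(propan-2-yl)-1,2,3,3a,4,7,8,8a-octahydroazulen-4-ol | O[C@@H]1C=C(C)CC[C@@]2(C)CC[C@]3(C(C)C)O[C@]123 | intermediate
21 | (3R,3aR,8aS)-3-hydroxy-6,8a-dimethyl-3-(propan-2-yl)-2,3,3a,7,8,8a-hexahydroazulen-4(1H)-one | O=C1C=C(C)CC[C@@]2(C)CC[C@@](O)(C(C)C)[C@H]12 | intermediate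
22 | (3R,3aS,4S,8aS)-6,8a-dimethyl-3-(propan-2-yl)-1,2,3,3a,4,7,8,8a-octahydroazulene-3,4-diol | O[C@H]1C=C(C)CC[C@@]2(C)CC[C@@](O)(C(C)C)[C@H]12 | intermediate
23 | 4-methoxybenzoyl chloride | COc1ccc(cc1)C(Cl)=O | starting material
24 | (3R,3aS,4S,8aS)-3-hydroxy-6,8a-dimethyl-3-(propan-2-yl)-1,2,3,3a,4,7,8,8a-octahydroazulen-4-yl 4-methoxybenzoate | COc1ccc(C(=O)O[C@H]2C=C(C)CC[C@@]3(C)CC[C@@](O)(C(C)C)[C@H]23)cc1 | target

## Step count and least certain steps

Total step count: 13. Longest linear sequence: 11 (steps 1–4 and 7–13); steps 5–6 form the side branch.

Step 7 (key step). Most likely failure: insufficient enantioselectivity or sluggish conjugate addition. The seven-membered dienone and the functionalised Grignard reagent 13 lie outside the best-behaved range of this catalysis (six-membered enones, simple alkyl groups), and uncatalysed 1,2-addition is a background path. Fallback, from 8 and 12 back to the route at 19: 13 is added to 8 with an achiral copper catalyst (CuBr·SMe2, 10 mol %, THF, −40 °C) to give the racemic keto ketal F1, and the acid treatment of step 8 gives the racemic dienone F2. Reduction with the oxazaborolidine of step 9 fixes the carbinol configuration whatever the quaternary centre, so the two enantiomers become 19 and its diastereomer, the (4R,8aR)-dienol F3. These are separated by chromatography and 19 continues; half of the material is given up.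

Step 11. Most likely failure: ionisation at the wrong epoxide carbon (C4 instead of C5), followed by elimination to allylic alcohols, or dehydration and retro-aldol cleavage of the product on the Lewis acid. Both epoxide carbons are fully substituted, so only the hydride participation distinguishes them. Fallback, from 20 back to the route at 21: 20 is oxidised (Dess–Martin periodinane, NaHCO3, CH2Cl2) to the α,β-epoxy ketone F4, and SmI2 (2.2 equiv, THF/MeOH, −90 °C) cleaves the Cα–O bond by electron transfer. The resulting β-alkoxy enolate of trivalent samarium is protonated at C5 from the face away from C15 and from the C4 alkoxide, which should give 21.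

Step 10. Most likely failure: poor site selectivity between the two allylic alkenes (oxygen delivered to C7=C8) or oxidation of the bis-allylic alcohol back to the dienone, because both alkenes can reach the metal-bound peroxide. Fallback, from 15 back to the route at 21: step 8 is stopped after the hydrolysis stage and 16 is isolated. Ring A is then closed as an aldol addition under equilibrating conditions (KOt-Bu, 0.2 equiv, t-BuOH/THF, 0 °C), 21 is separated from its cis-fused isomer A2, and A2 is returned to the equilibration. This makes the C4–C5 pair by C–C bond formation instead of oxidation and hydride shift, at the price of lower stereocontrol.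

Step 9. Most likely failure: low or reversed facial selectivity, because both carbonyl substituents are alkenyl groups and the intrinsic bias of the ring may oppose the catalyst. Fallback, from 18 back to the route at 19: Luche reduction (NaBH4, CeCl3·7H2O, MeOH, −40 °C), chromatographic separation of 19 from its C6 epimer, the (4S,8aS)-dienol F5, and return of F5 to 18 by MnO2 oxidation for recycling.

## Further compounds

F1 | step 7 | rac-6-{2-[5,5-dimethyl-2-(propan-2-yl)-1,3-dioxan-2-yl]ethyl}-3,6-dimethylcyclohept-2-en-1-one | O=C1C=C(C)CCC(C)(CCC2(C(C)C)OCC(C)(C)CO2)C1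
F2 | step 7 | rac-6,8a-dimethyl-3-(propan-2-yl)-2,7,8,8a-tetrahydroazulen-4(1H)-one | O=C1C=C(C)CCC2(C)CCC(C(C)C)=C12
F3 | step 7 | (4R,8aR)-6,8a-dimethyl-3-(propan-2-yl)-1,2,4,7,8,8a-hexahydroazulen-4-ol | O[C@@H]1C=C(C)CC[C@]2(C)CCC(C(C)C)=C12
F4 | step 11 | (3R,3aR,8aS)-3,3a-epoxy-6,8a-dimethyl-3-(propan-2-yl)-2,3,3a,7,8,8a-hexahydroazulen-4(1H)-one | O=C1C=C(C)CC[C@@]2(C)CC[C@]3(C(C)C)O[C@]123
F0 | step 10 | none | none
F5 | step 9 | (4S,8aS)-6,8a-dimethyl-3-(propan-2-yl)-1,2,4,7,8,8a-hexahydroazulen-4-ol | O[C@H]1C=C(C)CC[C@@]2(C)CCC(C(C)C)=C12
A1 | alternative 1 | (1R,2S,3S)-2-[(1S)-1-hydroxyprop-2-en-1-yl]-3-methyl-3-(3-methylbut-3-en-1-yl)-1-(propan-2-yl)cyclopentan-1-ol | C=C[C@H](O)[C@@H]1[C@@](C)(CCC(C)=C)CC[C@@]1(O)C(C)C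
A2 | alternative 2 | (3S,3aS,8aS)-3-hydroxy-6,8a-dimethyl-3-(propan-2-yl)-2,3,3a,7,8,8a-hexahydroazulen-4(1H)-one | O=C1C=C(C)CC[C@@]2(C)CC[C@](O)(C(C)C)[C@@H]12
A3 | alternative 3 | (1S,2R,4aS,8aR)-2,8a-dihydroxy-4a,7-dimethyl-2-(propan-2-yl)-1,2,3,4,4a,5,6,8a-octahydronaphthalen-1-yl methanesulfonate | CC1=C[C@]2(O)[C@@H](OS(C)(=O)=O)[C@](O)(C(C)C)CC[C@]2(C)CC1
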